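Two substrates compete for one coupling partner. Let a be the fraction of charged starting material still present, and b the same fraction of second substrate.

common to all: starting material 0.20 M

| flask | coupling partner | second substrate | catalyst | remark | time |
|---|---|---|---|---|---|
| south | 0.26 M | 0.40 M | 2 mM | run made earlier |  |
| west | 0.41 M | 0.40 M | 2 mM | run made earlier |  |
| ash | 0.600 M | 0.400 M | 2.0 mM |  | 20 min |
| birch | 0.300 M | 0.400 M | 2.0 mM |  | 20 min |

| run | time / min | starting material / % | isomer of the product / % | target / % | uncatalysed product / % |
|---|---|---|---|---|---|
| south | 0.833 | 82.5 | 0 | 14.5 | 3.7 |
| south | 2.00 | 71.5 | 0.4 | 22.7 | 4.6 |
| south | 4.00 | 64.1 | 2.7 | 27.9 | 5.5 |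
| south | 10.0 | 60.4 | 5.9 | 27.4 | 6.3 |
| west | 1.33 | 65.2 | 0 | 29.2 | 5.4 |
| west | 4.00 | 46.5 | 3.1 | 41.1 | 8.6 |
| west | 6.00 | 41.1 | 5.8 | 44.5 | 10.0 |
| west | 10.0 | 37.3 | 7.3 | 44.6 | 10.2 |

(standard deviation of a reading: 0.5 percentage points)

- which of these there is most of at the end, counted by the starting material in it, ash (target / uncatalysed product / starting material / isomer of the product)
- which of these there is most of at the end, counted by the starting material in it, birch (target / uncatalysed product / starting material / isomer of the product)
- amount of the one of these that there is most of at the end, in percent of the starting material charged, ash
- amount of the one of these that there is most of at the end, in percent of the starting material charged, birch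

- what was read earlier has a scatter of 0.5 percentage points, one standard deviation
- candidate steps: starting material + coupling partner + catalyst -> catalyst + target; second substrate + coupling partner + catalyst -> catalyst + second product; target <-> isomer of the product; starting material + coupling partner -> uncatalysed product

Each substrate loses its fraction at a rate proportional to the partner, and the catalyst is regenerated. Dividing one fractional rate by the other therefore removes partner and time, and ln a over ln b stays constant while the catalyst stays constant. Second substrate was not read, so b comes from the partner balance, taking the partner as spent. South gives 0.838 for that ratio, the competition exponent s, a selectivity factor. But west gives 0.793, which is lower. West was still falling at its last reading, though, and partner left there would raise its figure, so s stays as south reads it.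

Birch charges less partner than both substrates could take, so partner is the limiting reagent. A straight line between the two plateaus puts a at 54.2%. A straight line has no grounds, however, so s must test it: that a, with its b, consumes 99.6% of birch's partner, and the estimate stands.

Ash charges partner equal to both substrates together, so s relates a to b but does not say how far they go. South's first reading gives a fractional rate of 0.688 min⁻¹ at ash's opening partner. If a and b fell together, 1/a would grow linearly and a would reach 6.78%. Yet s lies below unity, so b runs ahead of a and late partner is scarcer; scaling the rate by that late shortfall gives 9.06%, a higher figure. Taking the middle, and reading the uncatalysed share of consumed starting material from west and the isomer share from south, I expect target near 63.4% in ash. The two runs disagree on the isomer share, which is the weakest step.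

The forecast, reasoning that “the coupling partner runs out, shared with the second substrate”, gave target at 64% (59% to 71%) for ash and starting material at 54% (52% to 56.5%) for birch.

    starting material + coupling partner + catalyst → catalyst + target (k = 8.30 M⁻² s⁻¹)
    second substrate + coupling partner + catalyst → catalyst + second product (k = 12.0 M⁻² s⁻¹)
    target ⇌ isomer of the product (K = 0.270, k = 5.10 × 10⁻⁴ s⁻¹)
    starting material + coupling partner → uncatalysed product (k = 0.00330 M⁻¹ s⁻¹)

Ash ends with target at 62.1% and birch with starting material at 54.3%, both inside the forecast's ranges. Per unit of its own amount, starting material falls at 0.829 of the pace of second substrate, so birch's 47.9% of second substrate, raised to s = 0.838, gives a = 54.0%, and that flask holds 54.3%. In the neighbour of ash charged with 1.6 M of second substrate, 66.1% of that substrate remains at 20.0 min, s gives a = 70.7%, and the flask holds 71.0%.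

The readings are simulated from invented constants; scatter was added.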